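In the spring run the electrophile disappears more slowly than the nucleophile arrives: between 8.00 min and 15.0 min it falls by 0.481 of the amount fed in that interval, about half, and over the same stretch the winter run gives 0.455.

in all of them: electrophile 0.10 M
- spring: nucleophile 0.95 equiv (fed, over 20 min); run made earlier; the fed solution adds 0.20 times the starting volume
- winter: nucleophile 1.4 equiv (fed, over 20 min); run made earlier; the fed solution adds 0.20 times the starting volume
- Friday's: nucleophile 1.10 equiv (fed, over 20 min); the fed solution adds 0.20 times the starting volume; time 20 min
- Monday's: nucleophile 2.10 equiv (fed, over 20 min); the fed solution adds 0.20 times the starting volume; time 20 min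

- spring (time / min: electrophile / %, target / %): 3.00: 96.8, 3.1; 6.00: 91.7, 7.2; 8.00: 87.0, 10.6; 12.0: 78.0, 15.4; 15.0: 71.0, 18.4
- winter (time / min: electrophile / %, target / %): 1.00: 99.3, 0.7; 2.00: 98.6, 1.5; 4.00: 92.7, 5.7; 8.00: 81.3, 14.7; 15.0: 59.0, 25.6

(each reading ± 0.5 percentage points)

- charges are per starting volume, the dose included; the dosed solution carries all of it
- the analysis behind the earlier runs scatters by 0.5 percentage points, standard deviation
- steps thought possible: target -> over-reaction product; electrophile + nucleophile -> acid set free + target; nucleophile + acid set free <-> protonated nucleophile

* part of the electrophile that has reacted at the end, Friday's
* part of the electrophile that has reacted at the end, Monday's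
* what raising the equivalents of nucleophile from its lowest to its highest value here does to the part of the electrophile that has reacted (changes below 5 percentage points count as none) (it falls / no change / it rises)

The bench rule says that an equivalent and a little over finishes an electrophile, and Friday's 1.10 equiv obeys it. These two ratios speak against the rule. They suggest that two nucleophiles leave the solution per electrophile reacted, one becoming target and one held by the acid set free as protonated nucleophile. The rate of the step to target is first order in c(nucleophile), so the free nucleophile is the concentration to watch.

My own reckoning therefore treats the nucleophile as the limiting reagent in Friday's flask and uses the ceiling, the conversion at which the charged nucleophile is used two per electrophile: 55.0% for Friday's, half the equivalents. For Monday's the same ratio gives 105%, above the whole charge of electrophile, whereas Friday's lies below it. That is the border of the rule: for Monday's the ceiling sets no limit below the whole charge.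

The forecast reads the runs the same way, “Conversion therefore tends towards a ceiling of half the equivalents”, and gives 45% (40% to 50%) for Friday's, 76% (67% to 84%) for Monday's, and it rises.

Friday's flask gives 44.7% and Monday's 72.8%; for the trend the answer is it rises, by 28 percentage points.

    target → over-reaction product (k = 0.00123 s⁻¹)
    electrophile + nucleophile → acid set free + target (k = 0.0330 L mol⁻¹ s⁻¹)
    nucleophile + acid set free ⇌ protonated nucleophile, settled at all times (K = 370 L mol⁻¹)

Friday's flask is not at rest at 20 min: 55% of the electrophile and 23% of the nucleophile remain, and protonated nucleophile stands at 0.0331 M, more than the 0.00419 M of free acid. At 200 min conversion reaches 81.4%, above the ceiling, with protonated nucleophile at 0.0225 M, less than the 0.0454 M of free acid. Friday's flask stands below the ceiling at 20 min and has passed it by 200 min. Friday's recipe at 0.25 M of electrophile keeps its equivalents, so the ceiling stays 55.0%; that flask gives 51.2%, below it.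

All runs are calculated with constants of no real substance; the scatter is artificial.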